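(The earlier runs and the new flask are calculated for an exercise, and the scatter is random.)

Every X unit stays in the closed flask, so what leaves the solid must appear as D or as a product.

| flask | X | remark | time |
|---|---|---|---|
| elm | 0.20 M | run made earlier |  |
| flask | 0.10 M |  | 15 d |

- elm (time / h: J / %): 3.00: 0.8; 4.00: 0.8; 6.00: 4.8; 10.0: 2.2; 15.0: 6.4; 25.0: 9.0; 40.0: 12.5

(each reading ± 1 percentage point)

- when, up to 15 d, the flask holds most J
- the amount of J, in percent of the X charged, at that time

- percent here means X units held: one Z or L counts as two
- percent here means X units held: one Q counts as three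
- X is a solid; its amount is given per volume of the solution
- the numbers in the tables scatter with a standard deviation of 1 percentage point
- reactions considered so far: D -> J; 2 D -> Z; X <-> D; D + Z -> Q; J -> G; Z -> L; J <-> E
- at the start none of X is in solution

We assume that while solid X stands, D holds one concentration whatever the charge. J is then made at zero order in the charge. We read the last row of the elm run, where the scatter weighs least: 12.5% of 0.20 M in 40.0 h, which is 0.625 mM h⁻¹. The flask's charge over this rate gives 6.67 d, our clearing time. But other paths also draw on D, and the reading counts J net of its losses. So we expect the solid gone, and J at its peak, somewhat before that time.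

The forecast also holds that “this absolute rate should not depend on the charge”. It gives 25% at 3.5 d, earlier than our clearing time.

The flask gives 56.2% at 4.26 d.

    D → J (k = 0.00599 min⁻¹)
    2 D → Z (k = 0.119 L mol⁻¹ min⁻¹)
    X ⇌ D, rate k3*(cs3 - [D]) while solid is left; crystals form when [D] > cs3 (solubility = 4.00 mM, k = 0.0106 min⁻¹)
    D + Z → Q (k = 0.0196 L mol⁻¹ min⁻¹)
    J → G (k = 9.37 × 10⁻⁵ min⁻¹)
    Z → L (k = 6.04 × 10⁻⁴ min⁻¹)
    J ⇌ E (K = 0.750, k = 9.77 × 10⁻⁵ min⁻¹)

In the flask, X still stood at 63.4% at 1.50 d, with D at 2.47% and J at 25.8%. By 4.26 d X was at 0% and J stood at its peak, then fell to 31.8% at 7.50 d as G and E grew. Our clearing time ran 1.57 times the flask's peak time, and at that peak E and G together held 33.4%.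

For a neighbour flask with 0.060 M of X, the clearing time is 4.00 d, shorter than the flask's. By our reckoning J has less time to pass on there, so we expect its peak share to rise. The computed peak is 65.6%, above the flask's 56.2%.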